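**Retrosynthetic overview**
- The C–N bond between the halves is cut last. Aminoresorcylate 36 displaces the methoxy group of hydroxy(methoxy)quinone 26 (vinylogous ester to vinylogous amide), and both partners carry the same decalin.
- Both C11–aryl bonds go back to one aldehyde 19 (C11 on quaternary C9) and an aryllithium. The benzylic oxygen is then removed by radical deoxygenation.
- Feature used: in the trans-decalin (ring A = C1–C5, C10; ring B = C5–C10) the methyls sit on C4, C5, C8 and C9, and C10 bears H. The open chain C9–C8–C7–C6–C5(CH3)=C10H–C1–C2–C3=C4(CH3) is therefore Markovnikov-matched to a cation on C9, which can form C9–C10 and then C5–C4 with no methyl or hydride shift afterwards.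
- Triene 16 comes from (S)-citronellal (C5–C9, C11, the C8 stereocentre) and pent-3-yn-1-ol (C1–C4), joined at C10–C1 by Negishi coupling.
- Ring order: B and then A in one operation (step 12). The arene and quinone rings are bought as benzene derivatives.

Key step: step 12

Remark: "Dec" is the (1R,2S,4aS,8aS)-1,2,4a,5-tetramethyl-1,2,3,4,4a,7,8,8a-octahydronaphthalen-1-yl unit of the target, with 5-CH3, 8-CH3 and 9-CH3 on one face and 10-H and C11 on the other. The 8a descriptor reads R while C11 bears oxygen.
Remark: C6 of epoxide 5 and the carbinol carbon C11 of 22, 23 and 30–32 should form as epimer mixtures. They are written without configuration because both centres are erased later.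

**Step 1**
Reactants: 1 (S)-citronellal
Product: 2 (3S)-3,7-dimethyl-2-methylideneoct-6-enal
Conditions: 37% aq. HCHO, pyrrolidine (10 mol%), EtCO2H (10 mol%), i-PrOH, 45 °C
Reagents that add atoms: formaldehyde, C=O
Why: Amine-catalysed Mannich condensation–elimination (alpha-methylenation of an aldehyde) places the future C9-methyl carbon on C9, and the C8 centre lies outside the enamine and enal pi systems and keeps its S configuration.

**Step 2**
Reactants: 2 (3S)-3,7-dimethyl-2-methylideneoct-6-enal
Product: 3 (3S)-3,7-dimethyl-2-methylideneoct-6-en-1-ol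
Conditions: NaBH4, CeCl3·7H2O, MeOH, 0 °C
Reagents that add atoms: none
Why: Luche reduction gives clean 1,2-reduction of the enal and leaves both alkenes and the C8 centre alone.

**Step 3**
Reactants: 3 (3S)-3,7-dimethyl-2-methylideneoct-6-en-1-ol
Product: 4 tert-butyl{[(3S)-3,7-dimethyl-2-methylideneoct-6-en-1-yl]oxy}diphenylsilane
Conditions: TBDPSCl, imidazole, CH2Cl2, rt
Reagents that add atoms: tert-butyl(chloro)diphenylsilane, CC(C)(C)[Si](Cl)(c1ccccc1)c1ccccc1
Why: Standard silylation of a primary alcohol installs a large, acid- and base-tolerant group on C11 that later serves as the steric marker at C9.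

**Step 4**
Reactants: 4 TBDPS ether
Product: 5 tert-butyl{[(3S)-5-(3,3-dimethyloxiran-2-yl)-3-methyl-2-methylidenepentyl]oxy}diphenylsilane
Conditions: mCPBA (1.0 equiv), CH2Cl2, −20 to 0 °C
Reagents that add atoms: 3-chloroperbenzoic acid, OOC(=O)c1cccc(Cl)c1
Why: Prilezhaev epoxidation picks the electron-rich trisubstituted alkene over the 1,1-disubstituted one, which is deactivated by its allylic oxygen and shielded by the silyl group, and this is more dependable than a selective ozonolysis.

**Step 5**
Reactants: 5 epoxide
Product: 6 (4S)-5-[(tert-butyldiphenylsilyloxy)methyl]-4-methylhex-5-enal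
Conditions: H5IO6, THF–Et2O, 0 °C
Reagents that add atoms: none
Why: Periodic acid opens the epoxide and cleaves the resulting glycol in one operation (Malaprade-type cleavage), while the remaining alkene and the TBDPS ether are inert.

**Step 6**
Reactants: 6 aldehyde
Product: 7 tert-butyl{[(3S)-3-methyl-2-methylidenehept-6-yn-1-yl]oxy}diphenylsilane
Conditions: dimethyl (1-diazo-2-oxopropyl)phosphonate, K2CO3, MeOH, rt
Reagents that add atoms: dimethyl (1-diazo-2-oxopropyl)phosphonate, CC(=O)C(=[N+]=[N-])P(=O)(OC)OC
Why: Ohira–Bestmann homologation (Seyferth–Gilbert type) turns the aldehyde into the terminal alkyne, adding C10 under mild base that does not reach the remote C8 centre.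

**Step 7**
Reactants: 7 alkyne
Product: 9 tert-butyl{[(3S,6E)-7-iodo-3,6-dimethyl-2-methylidenehept-6-en-1-yl]oxy}diphenylsilane, via alkenylalane 8 (not isolated)
Conditions: AlMe3, Cp2ZrCl2 (25 mol%), CH2Cl2, 0 °C to rt; then I2, THF, −30 °C
Reagents that add atoms: trimethylaluminium, C[Al](C)C; iodine, [I][I]
Why: Negishi zirconium-catalysed carboalumination adds CH3 and Al syn across the alkyne (methyl on C5) and iodinolysis proceeds with retention to give only the E-iodide, and 1,1-disubstituted alkenes and silyl ethers do not react under these conditions.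

**Step 8**
Reactants: 10 pent-3-yn-1-ol
Product: 12 2,2,3-trimethyl-5,6-dihydro-2H-1,2-oxasiline, via dimethylsilyl ether 11 (not isolated)
Conditions: (Me2HSi)2NH, neat, 60 °C, evaporate; then [Cp*Ru(MeCN)3]PF6 (2 mol%), CH2Cl2, 0 °C to rt
Reagents that add atoms: 1,1,3,3-tetramethyldisilazane, C[SiH](C)N[SiH](C)C
Why: O-silylation followed by ruthenium-catalysed intramolecular trans-hydrosilylation (6-endo-dig) lets the tether place silicon on C4, and the six-membered ring forces silicon cis to the chain, which is the Z geometry required.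

**Step 9**
Reactants: 12 cyclic siloxane
Product: 13 (Z)-4-(trimethylsilyl)pent-3-en-1-ol
Conditions: MeLi, Et2O, 0 °C to rt; aq. NH4Cl
Reagents that add atoms: methyllithium, [Li]C
Why: Nucleophilic substitution at silicon opens the Si–O bond and converts SiMe2O into the smallest possible silyl group, SiMe3, without touching the alkene geometry.

**Step 10**
Reactants: 13 (Z)-4-(trimethylsilyl)pent-3-en-1-ol
Product: 14 [(Z)-5-iodopent-2-en-2-yl]trimethylsilane
Conditions: PPh3, I2, imidazole (premixed), CH2Cl2, 0 °C
Reagents that add atoms: iodine, [I][I]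
Why: Appel-type iodination of a primary alcohol is used, and premixing the phosphine with iodine leaves no free iodine to attack the vinylsilane.

**Step 11**
Reactants: 14 [(Z)-5-iodopent-2-en-2-yl]trimethylsilane; 9 (E)-alkenyl iodide
Product: 16 tert-butyl{[(3S,6E,10Z)-3,6-dimethyl-2-methylidene-11-(trimethylsilyl)dodeca-6,10-dien-1-yl]oxy}diphenylsilane, via alkylzinc iodide 15 (not isolated)
Conditions: 14, Zn dust, LiCl, THF, 40 °C; then 9, PdCl2(dppf) (5 mol%), THF, rt to 40 °C
Reagents that add atoms: none
Why: Zinc insertion into the primary iodide and Negishi coupling of the homoallylic zinc reagent with the alkenyl iodide form C10–C1 with retention of both the E and the Z alkene.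

**Step 12**
Reactants: 16 triene
Product: 17 tert-butyl{[(1R,2S,4aS,8aR)-1,2,4a,5-tetramethyl-1,2,3,4,4a,7,8,8a-octahydronaphthalen-1-yl]methoxy}diphenylsilane
Conditions: (R,R)-[N,N'-bis(3,5-di-tert-butylsalicylidene)-1,2-cyclohexanediaminato]cobalt (10 mol%), N-fluoro-2,4,6-trimethylpyridinium triflate (1.5 equiv), PhSiH3 (1.5 equiv, slow addition), (CF3)2CHOH–CH2Cl2, 0 °C, Ar
Reagents that add atoms: none
Why: Proposed new method: the divalent cobalt salen complex is oxidised by the N-fluoropyridinium salt and converted by PhSiH3 into a cobalt hydride, which passes a hydrogen atom to the =CH2 terminus of 16 (this creates the C9 methyl), and the tertiary C9 radical is caught by cobalt and oxidised to an alkylcobalt that reacts as a C9 cation. The closest known reaction types are cobalt-salen hydrogen-atom-transfer-initiated radical-polar crossover polyene cyclizations that end on arenes and Lewis-acid-promoted vinylsilane-terminated cation-olefin cyclizations, and their combination on a triene with this methyl pattern is untested. Ring B closes 6-endo-trig when C10 of the E-alkene attacks C9 and leaves the tertiary C5 cation, and a radical closure would make the same bond because 5-methylhex-5-enyl radicals also prefer the 6-endo mode. Ring A closes 6-endo-trig by ipso attack of C4 on C5, the C3 cation being held by the beta C–Si bond so that loss of the silyl group fixes the alkene at C3=C4, and the Z geometry (chain cis to silicon) is the one that allows this overlap in an endocyclic closure. C10 and C5 follow from anti addition across the E-alkene in a chair-chair fold (trans fusion, 10-H anti to 5-CH3) whose sense is set by the C8 methyl lying equatorial, and C9 follows from the rotamer that places the large CH2OTBDPS group equatorial and the small new methyl axial, syn to the 5-CH3. The step needs hydrogen-atom transfer to the 1,1-disubstituted alkene only and ipso rather than 5-exo attack on the terminator, the first secured by the open =CH2 terminus set against two shielded trisubstituted alkenes and the second by the beta-silicon effect and the small SiMe3 group.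

**Step 13**
Reactants: 17 decalin silyl ether
Product: 18 [(1R,2S,4aS,8aR)-1,2,4a,5-tetramethyl-1,2,3,4,4a,7,8,8a-octahydronaphthalen-1-yl]methanol
Conditions: TBAF, THF, 50 °C
Reagents that add atoms: none
Why: Fluoride cleavage of the silyl ether should proceed with gentle heating despite the neopentyl position, and nothing else in the molecule responds to fluoride.

**Step 14**
Reactants: 18 decalin alcohol
Product: 19 (1R,2S,4aS,8aR)-1,2,4a,5-tetramethyl-1,2,3,4,4a,7,8,8a-octahydronaphthalene-1-carbaldehyde
Conditions: Dess–Martin periodinane, CH2Cl2, rt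
Reagents that add atoms: none
Why: Dess–Martin oxidation gives the aldehyde on quaternary C9, which has no alpha hydrogen and therefore cannot epimerise or enolise.

**Step 15**
Reactants: 20 1,2,4,5-tetramethoxybenzene; 19 decalin aldehyde
Product: 22 (Dec)(2,3,5,6-tetramethoxyphenyl)methanol, via aryllithium 21 (not isolated)
Conditions: 20, n-BuLi, THF, 0 °C to rt; then 19, −78 to 0 °C
Reagents that add atoms: none
Why: Directed ortho-lithiation between two methoxy groups and 1,2-addition to a non-enolisable aldehyde form C11–aryl, and the new carbinol configuration is irrelevant.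

**Step 16**
Reactants: 22 carbinol
Product: 23 O-[(Dec)(2,3,5,6-tetramethoxyphenyl)methyl] S-methyl dithiocarbonate
Conditions: NaHMDS, THF, −78 °C; CS2; MeI, to rt
Reagents that add atoms: carbon disulfide, S=C=S; iodomethane, C[I]
Why: Xanthate formation through the sodium alkoxide is the usual way to activate a hindered secondary alcohol for radical deoxygenation.

**Step 17**
Reactants: 23 xanthate
Product: 24 3-(Dec-methyl)-1,2,4,5-tetramethoxybenzene
Conditions: Bu3SnH, AIBN (cat.), toluene, 110 °C
Reagents that add atoms: none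
Why: Barton–McCombie deoxygenation through a benzylic radical avoids the cations that would invite Wagner–Meerwein shifts at C9 or protonation of the C3=C4 alkene.

**Step 18**
Reactants: 24 tetramethoxyarene
Product: 25 3-(Dec-methyl)-2,5-dimethoxy-1,4-benzoquinone
Conditions: (NH4)2Ce(NO3)6, MeCN–H2O, 0 °C
Reagents that add atoms: water, O
Why: Oxidative demethylation of a para-dimethoxy pair gives the quinone, both para pairs lead to the same product by symmetry, and the arene is far easier to oxidise than the hindered alkene.

**Step 19**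
Reactants: 25 dimethoxyquinone
Product: 26 3-(Dec-methyl)-2-hydroxy-5-methoxy-1,4-benzoquinone (isospongiaquinone)
Conditions: KOH, MeOH–H2O, rt; then dilute HCl, 0 °C
Reagents that add atoms: potassium hydroxide, [K+].[OH-]
Why: Regioselective saponification of a vinylogous ester should occur because the C2 methoxy group is twisted out of conjugation by the neighbouring CH2-Dec group and is exchanged first, after which the quinone anion resists further attack.

**Step 20**
Reactants: 27 4,6-dibromoresorcinol
Product: 28 1,5-dibromo-2,4-bis(methoxymethoxy)benzene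
Conditions: MOMCl, i-Pr2NEt, CH2Cl2, 0 °C to rt
Reagents that add atoms: chloromethyl methyl ether, COCCl
Why: Standard acetal protection of both phenols gives ethers that tolerate and coordinate organolithium reagents, and the second bromine stores the ester position so that no halogenation is needed once the alkene is present.

**Step 21**
Reactants: 28 dibromide; 19 decalin aldehyde
Product: 30 [5-bromo-2,4-bis(methoxymethoxy)phenyl](Dec)methanol, via aryllithium 29 (not isolated)
Conditions: 28, n-BuLi (1.0 equiv), THF, −78 °C; then 19, −78 to 0 °C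
Reagents that add atoms: none
Why: A single bromine–lithium exchange gives an aryllithium whose remaining bromine is meta, so no aryne can form, and this reagent adds to the non-enolisable aldehyde.

**Step 22**
Reactants: 30 bromo carbinol
Product: 31 methyl 5-[(Dec)(hydroxy)methyl]-2,4-bis(methoxymethoxy)benzoate
Conditions: Pd(OAc)2 (5 mol%), Xantphos (10 mol%), CO (1 atm), MeOH, Et3N, 70 °C
Reagents that add atoms: carbon monoxide, [C-]#[O+]; methanol, CO
Why: Palladium-catalysed methoxycarbonylation of the aryl bromide installs the ester under neutral conditions that leave the alcohol, the acetals and the alkene untouched.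

**Step 23**
Reactants: 31 hydroxy ester
Product: 32 methyl 5-{(Dec)[(methylsulfanyl)carbonothioyloxy]methyl}-2,4-bis(methoxymethoxy)benzoate
Conditions: NaHMDS, THF, −78 °C; CS2; MeI, to rt
Reagents that add atoms: carbon disulfide, S=C=S; iodomethane, C[I]
Why: Xanthate formation as in step 16 is used, and the alkoxide is meta to the hindered ester and cannot reach it.

**Step 24**
Reactants: 32 xanthate
Product: 33 methyl 5-(Dec-methyl)-2,4-bis(methoxymethoxy)benzoate
Conditions: Bu3SnH, AIBN (cat.), toluene, 110 °C
Reagents that add atoms: none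
Why: Barton–McCombie deoxygenation is run only after the aryl bromide has been used up, so the tin hydride meets no competing C–Br bond.

**Step 25**
Reactants: 33 bis-MOM ester
Product: 34 methyl 5-(Dec-methyl)-2,4-dihydroxybenzoate
Conditions: HCl (cat.), MeOH, 40 °C
Reagents that add atoms: none
Why: Acid-catalysed acetal exchange with methanol frees both phenols under conditions that routinely spare trisubstituted alkenes placed next to phenols, as in prenylated phenols.

**Step 26**
Reactants: 34 dihydroxybenzoate
Product: 35 methyl 5-(Dec-methyl)-2,4-dihydroxy-3-[(E)-(4-nitrophenyl)diazenyl]benzoate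
Conditions: 4-O2NC6H4N2BF4, Na2CO3, THF–MeOH–H2O, 0 °C
Reagents that add atoms: 4-nitrobenzenediazonium tetrafluoroborate, [O-][N+](=O)c1ccc(cc1)[N+]#N.F[B-](F)(F)F
Why: Azo coupling of the phenolate can take place only at C3, the one free position ortho to an oxygen, and diazonium ions ignore unactivated alkenes, unlike nitrating or halogenating agents.

**Step 27**
Reactants: 35 azo compound
Product: 36 methyl 3-amino-5-(Dec-methyl)-2,4-dihydroxybenzoate
Conditions: Na2S2O4, THF–EtOH–H2O, 50 °C, Ar
Reagents that add atoms: none
Why: Dithionite cleavage of an ortho-hydroxyazo compound is the classical route to aminophenols and affects neither the alkene nor the ester.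

**Step 28**
Reactants: 36 aminoresorcylate; 26 isospongiaquinone
Product: 37 nakijiquinone F
Conditions: EtOH, AcOH (cat.), 50 °C, Ar, dark
Reagents that add atoms: none
Why: Addition–elimination of the amine at C5 of the quinone (aminolysis of a vinylogous ester) forms the C–N bond at the only carbon that bears a leaving group, and no stereocentre is involved.

**Compound list**
1 | (S)-citronellal | O=CC[C@@H](C)CCC=C(C)C | starting material
2 | (3S)-3,7-dimethyl-2-methylideneoct-6-enal | C=C(C=O)[C@@H](C)CCC=C(C)C | intermediate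
3 | (3S)-3,7-dimethyl-2-methylideneoct-6-en-1-ol | C=C(CO)[C@@H](C)CCC=C(C)C | intermediate
4 | TBDPS ether of 3 | C=C(CO[Si](c1ccccc1)(c1ccccc1)C(C)(C)C)[C@@H](C)CCC=C(C)C | intermediate
5 | 6,7-epoxide of 4 (epimers at the oxirane CH) | C=C(CO[Si](c1ccccc1)(c1ccccc1)C(C)(C)C)[C@@H](C)CCC1OC1(C)C | intermediate
6 | (4S)-5-[(tert-butyldiphenylsilyloxy)methyl]-4-methylhex-5-enal | C=C(CO[Si](c1ccccc1)(c1ccccc1)C(C)(C)C)[C@@H](C)CCC=O | intermediate
7 | tert-butyl{[(3S)-3-methyl-2-methylidenehept-6-yn-1-yl]oxy}diphenylsilane | C=C(CO[Si](c1ccccc1)(c1ccccc1)C(C)(C)C)[C@@H](C)CCC#C | intermediate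
8 | (E)-alkenyl(dimethyl)alane from 7 | C=C(CO[Si](c1ccccc1)(c1ccccc1)C(C)(C)C)[C@@H](C)CC/C(C)=C/[Al](C)C | intermediate
9 | (3S,6E)-alkenyl iodide | C=C(CO[Si](c1ccccc1)(c1ccccc1)C(C)(C)C)[C@@H](C)CC/C(C)=C/I | intermediate
10 | pent-3-yn-1-ol | CC#CCCO | starting material
11 | dimethyl(pent-3-yn-1-yloxy)silane | CC#CCCO[SiH](C)C | intermediate
12 | 2,2,3-trimethyl-5,6-dihydro-2H-1,2-oxasiline | CC1=CCCO[Si]1(C)C | intermediate
13 | (Z)-4-(trimethylsilyl)pent-3-en-1-ol | OCC/C=C(/C)[Si](C)(C)C | intermediate
14 | [(Z)-5-iodopent-2-en-2-yl]trimethylsilane | ICC/C=C(/C)[Si](C)(C)C | intermediate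
15 | [(Z)-4-(trimethylsilyl)pent-3-en-1-yl]zinc iodide | I[Zn]CC/C=C(/C)[Si](C)(C)C | intermediate
16 | (3S,6E,10Z)-triene, key-step precursor | C=C(CO[Si](c1ccccc1)(c1ccccc1)C(C)(C)C)[C@@H](C)CC/C(C)=C/CC/C=C(/C)[Si](C)(C)C | intermediate
17 | (1R,2S,4aS,8aR)-decalin C11 TBDPS ether, key-step product | CC(C)(C)[Si](c1ccccc1)(c1ccccc1)OC[C@]1(C)[C@@H](C)CC[C@]2(C)C(C)=CCC[C@@H]12 | intermediate
18 | decalin C11 alcohol | OC[C@]1(C)[C@@H](C)CC[C@]2(C)C(C)=CCC[C@@H]12 | intermediate
19 | decalin C11 aldehyde | O=C[C@]1(C)[C@@H](C)CC[C@]2(C)C(C)=CCC[C@@H]12 | intermediate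
20 | 1,2,4,5-tetramethoxybenzene | COc1cc(OC)c(OC)cc1OC | starting material
21 | 2,3,5,6-tetramethoxyphenyllithium | [Li]c1c(OC)c(OC)cc(OC)c1OC | intermediate
22 | (Dec)(2,3,5,6-tetramethoxyphenyl)methanol | COc1cc(OC)c(OC)c(C(O)[C@]2(C)[C@@H](C)CC[C@]3(C)C(C)=CCC[C@@H]23)c1OC | intermediate
23 | S-methyl xanthate of 22 | COc1cc(OC)c(OC)c(C(OC(=S)SC)[C@]2(C)[C@@H](C)CC[C@]3(C)C(C)=CCC[C@@H]23)c1OC | intermediate
24 | 3-(Dec-methyl)-1,2,4,5-tetramethoxybenzene | COc1cc(OC)c(OC)c(C[C@]2(C)[C@@H](C)CC[C@]3(C)C(C)=CCC[C@@H]23)c1OC | intermediate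
25 | 3-(Dec-methyl)-2,5-dimethoxy-1,4-benzoquinone | COC1=CC(=O)C(OC)=C(C[C@]2(C)[C@@H](C)CC[C@]3(C)C(C)=CCC[C@@H]23)C1=O | intermediate
26 | 3-(Dec-methyl)-2-hydroxy-5-methoxy-1,4-benzoquinone (isospongiaquinone) | COC1=CC(=O)C(O)=C(C[C@]2(C)[C@@H](C)CC[C@]3(C)C(C)=CCC[C@@H]23)C1=O | intermediate
27 | 4,6-dibromoresorcinol | Oc1cc(O)c(Br)cc1Br | starting material
28 | 1,5-dibromo-2,4-bis(methoxymethoxy)benzene | COCOc1cc(OCOC)c(Br)cc1Br | intermediate
29 | 5-bromo-2,4-bis(methoxymethoxy)phenyllithium | COCOc1cc(OCOC)c(Br)cc1[Li] | intermediate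
30 | [5-bromo-2,4-bis(methoxymethoxy)phenyl](Dec)methanol | COCOc1cc(OCOC)c(C(O)[C@]2(C)[C@@H](C)CC[C@]3(C)C(C)=CCC[C@@H]23)cc1Br | intermediate
31 | methyl 5-[(Dec)(hydroxy)methyl]-2,4-bis(methoxymethoxy)benzoate | COCOc1cc(OCOC)c(C(O)[C@]2(C)[C@@H](C)CC[C@]3(C)C(C)=CCC[C@@H]23)cc1C(=O)OC | intermediate
32 | S-methyl xanthate of 31 | COCOc1cc(OCOC)c(C(OC(=S)SC)[C@]2(C)[C@@H](C)CC[C@]3(C)C(C)=CCC[C@@H]23)cc1C(=O)OC | intermediate
33 | methyl 5-(Dec-methyl)-2,4-bis(methoxymethoxy)benzoate | COCOc1cc(OCOC)c(C[C@]2(C)[C@@H](C)CC[C@]3(C)C(C)=CCC[C@@H]23)cc1C(=O)OC | intermediate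
34 | methyl 5-(Dec-methyl)-2,4-dihydroxybenzoate | COC(=O)c1cc(C[C@]2(C)[C@@H](C)CC[C@]3(C)C(C)=CCC[C@@H]23)c(O)cc1O | intermediate
35 | methyl 5-(Dec-methyl)-2,4-dihydroxy-3-[(E)-(4-nitrophenyl)diazenyl]benzoate | COC(=O)c1cc(C[C@]2(C)[C@@H](C)CC[C@]3(C)C(C)=CCC[C@@H]23)c(O)c(/N=N/c2ccc(cc2)[N+](=O)[O-])c1O | intermediate
36 | methyl 3-amino-5-(Dec-methyl)-2,4-dihydroxybenzoate | COC(=O)c1cc(C[C@]2(C)[C@@H](C)CC[C@]3(C)C(C)=CCC[C@@H]23)c(O)c(N)c1O | intermediate
37 | nakijiquinone F | COC(=O)c1cc(C[C@]2(C)[C@@H](C)CC[C@]3(C)C(C)=CCC[C@@H]23)c(O)c(NC2=CC(=O)C(O)=C(C[C@]3(C)[C@@H](C)CC[C@]4(C)C(C)=CCC[C@@H]34)C2=O)c1O | target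

**Step count**
Total steps: 28.
Longest linear sequence: 19 steps (1–7, 11–14, 21–28).

**Steps most likely to fail**

*1. Step 12.*
- What may go wrong: the C9 cation may be lost before ring B closes. Possible routes are a 1,2-hydride shift from C8 or C11, capture by its own silyloxy oxygen, or proton loss.
- The rotamer preference at C9, or the equatorial preference of the C8 methyl, may be too small, giving poor facial selectivity.
- The crowded C5–C4 bond may form too slowly, so that the C5 cation loses a proton after a single ring closure.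
- Fallback (known chemistry), setting out from 16 and coming back at 17:
  - TBAF in THF frees the allylic alcohol triene F1.
  - Sharpless asymmetric epoxidation (Ti(OiPr)4, D-(−)-diisopropyl tartrate, t-BuOOH, 4 Å molecular sieves, CH2Cl2, −20 °C) touches only the allylic alkene. It gives the (R)-epoxy alcohol F2 under reagent control.
  - TBDPSCl and imidazole give the epoxy silyl ether F3.
  - MeAlCl2 in CH2Cl2 at −78 °C starts an epoxide-initiated cation-olefin bicyclization with the same vinylsilane terminator. C10 opens the epoxide at tertiary C9 with inversion, so C9 is set by the epoxide and not by a rotamer preference.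
  - The product is the hydroxymethyl decalin F4, whose axial C9 substituent is CH2OH.
  - Conversion to the primary xanthate F5 (NaH, CS2, MeI) and Barton–McCombie reduction (Bu3SnH, AIBN, toluene, reflux) turn that CH2OH into the C9 methyl and give 17.

*2. Step 28.*
- What may go wrong: the aniline is weakly nucleophilic and flanked by two hydroxyl groups, and the hydroxyquinone sits partly as its unreactive anion, so substitution may be sluggish.
- Electron transfer between aminophenol and quinone, or a later ring closure of an ortho-hydroxyl group onto the quinone, may consume material.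
- Fallback, setting out from 25 and coming back at 37:
  - Exhaustive saponification (aq. NaOH, EtOH, reflux, then acid) gives the 2,5-dihydroxyquinone F6.
  - F6 is condensed with 36 in AcOH–EtOH with loss of water, a reaction 2,5-dihydroxy-3-alkylbenzoquinones are known to undergo with anilines.
  - Exchange should occur only at the unhindered C5 hydroxyl group, because the C2 hydroxyl group is blocked by the CH2-Dec neighbour.

*3. Step 26.*
- What may go wrong: electrophilic attack at C3 is slowed by crowding between two oxygens and by the ester, so the diazonium salt may decompose or couple at oxygen before C–N formation.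
- Fallback, setting out from 33 and coming back at 36:
  - TMPMgCl·LiCl (THF, 0 °C) removes the C3 proton between the two OMOM groups without touching the ester.
  - Tosyl azide converts the arylmagnesium into the aryl azide F7.
  - Staudinger reduction (PPh3, THF–H2O) gives the bis-MOM aniline F8.
  - HCl in MeOH, as in step 25, frees 36.

**Further compounds**
F1 | step 12 | (3S,6E,10Z)-3,6-dimethyl-2-methylidene-11-(trimethylsilyl)dodeca-6,10-dien-1-ol | C=C(CO)[C@@H](C)CC/C(C)=C/CC/C=C(/C)[Si](C)(C)C
F2 | step 12 | (R)-epoxy alcohol, {2-[(2S,5E,9Z)-5-methyl-10-(trimethylsilyl)undeca-5,9-dien-2-yl]oxiran-2-yl}methanol | OC[C@@]1(CO1)[C@@H](C)CC/C(C)=C/CC/C=C(/C)[Si](C)(C)C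
F3 | step 12 | TBDPS ether of F2 | CC(C)(C)[Si](c1ccccc1)(c1ccccc1)OC[C@@]1(CO1)[C@@H](C)CC/C(C)=C/CC/C=C(/C)[Si](C)(C)C
F4 | step 12 | decalin with axial CH2OH and equatorial CH2OTBDPS on C9 | CC(C)(C)[Si](c1ccccc1)(c1ccccc1)OC[C@]1(CO)[C@@H](C)CC[C@]2(C)C(C)=CCC[C@@H]12
F5 | step 12 | S-methyl xanthate of F4 | CC(C)(C)[Si](c1ccccc1)(c1ccccc1)OC[C@]1(COC(=S)SC)[C@@H](C)CC[C@]2(C)C(C)=CCC[C@@H]12
F6 | step 28 | 3-(Dec-methyl)-2,5-dihydroxy-1,4-benzoquinone | OC1=CC(=O)C(O)=C(C[C@]2(C)[C@@H](C)CC[C@]3(C)C(C)=CCC[C@@H]23)C1=O
F7 | step 26 | methyl 3-azido-5-(Dec-methyl)-2,4-bis(methoxymethoxy)benzoate | COCOc1c(N=[N+]=[N-])c(OCOC)c(C[C@]2(C)[C@@H](C)CC[C@]3(C)C(C)=CCC[C@@H]23)cc1C(=O)OC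
F8 | step 26 | methyl 3-amino-5-(Dec-methyl)-2,4-bis(methoxymethoxy)benzoate | COCOc1c(N)c(OCOC)c(C[C@]2(C)[C@@H](C)CC[C@]3(C)C(C)=CCC[C@@H]23)cc1C(=O)OC
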